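**Retrosynthetic overview**
1. Target 20 ⇒ iodoaryl allyl ether 17 by a one-pot aryl-radical 5-exo-trig cyclisation with O2 capture (forms C3–C3a and the CH2–OH bond, sets C3), then desilylation.
2. 17 ⇒ iodophenol 6 + racemic 1-arylallyl benzoate 15 by Ir-catalysed asymmetric allylic etherification (forms C2–O, sets C2).
3. 6 ⇐ catechol 1: mono-methylation, acetylation/Fries shift with acetic anhydride 3, iodination.
4. 15 ⇐ p-cresol 7: bromination/side-chain oxidation, Cu-catalysed methoxylation, silylation, vinylmagnesium bromide 13 then BzCl.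
5. Ring order: both benzene rings come from the starting materials; the dihydrofuran ring is the only ring made, and it is closed in the key step.

Assumption: in step 8 the (Sa,S,S) ligand is taken to give the S ether, by analogy with phenoxide and amine additions to cinnamyl electrophiles; if the first run shows the opposite sense, the antipodal ligand is used with no other change.

TIPS = triisopropylsilyl. L = (Sa,S,S)-O,O'-(1,1'-binaphthalene-2,2'-diyl) N,N-bis(1-phenylethyl)phosphoramidite.

**Step 1**
Reactants: 1 catechol (benzene-1,2-diol)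
Product: 2 2-methoxyphenol (guaiacol)
Conditions: MeI (1.0 equiv), Li2CO3 (0.6 equiv), DMF, 50 °C
Reagents that add atoms: iodomethane, CI
Why: Williamson mono-O-methylation, in which the weak base Li2CO3 ionises only one OH of catechol and the hydrogen-bonded OH of 2 reacts more slowly, so that residual 1 and a little 1,2-dimethoxybenzene are removed by extraction and distillation.

**Step 2**
Reactants: 2 2-methoxyphenol; 3 acetic anhydride
Product: 5 1-(4-hydroxy-3-methoxyphenyl)ethan-1-one (acetovanillone), via 2-methoxyphenyl acetate 4 (not isolated)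
Conditions: 3 (1.05 equiv), neat, 60 °C; then P2O5/MeSO3H (1:10), 50 °C
Reagents that add atoms: none
Why: O-acetylation followed by acid-promoted Fries rearrangement, in which the acylium ion is delivered para to the ester oxygen; the minor ortho-Fries and iso-acetovanillone isomers are removed by crystallisation.

**Step 3**
Reactants: 5 acetovanillone
Product: 6 1-(4-hydroxy-3-iodo-5-methoxyphenyl)ethan-1-one
Conditions: NIS (1.05 equiv), TsOH·H2O (10 mol %), MeCN, rt
Reagents that add atoms: N-iodosuccinimide, O=C1CCC(=O)N1I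
Why: Electrophilic aromatic iodination, directed to the only free position ortho to the phenol OH (para is blocked by the acetyl group), as in the iodination of vanillin.

**Step 4**
Reactants: 7 p-cresol (4-methylphenol)
Product: 10 3,5-dibromo-4-hydroxybenzaldehyde, via 2,6-dibromo-4-methylphenol 8 (not isolated), via 2,6-dibromo-4-(dibromomethyl)phenol 9 (not isolated)
Conditions: Br2 (4.1 equiv), o-dichlorobenzene, 35 °C then 155 °C; then H2O, 100 °C
Reagents that add atoms: bromine, BrBr; water, O
Why: Electrophilic ring dibromination at low temperature, thermal side-chain dibromination of the methyl group at high temperature and hydrolysis of the gem-dibromide to the aldehyde, the established one-pot process for this compound.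

**Step 5**
Reactants: 10 3,5-dibromo-4-hydroxybenzaldehyde
Product: 11 4-hydroxy-3,5-dimethoxybenzaldehyde (syringaldehyde)
Conditions: NaOMe (5 equiv), CuCl (10 mol %), DMF/MeOH, 110 °C (sealed); then aq HCl
Reagents that add atoms: sodium methoxide, C[O-].[Na+]
Why: Copper-catalysed Ullmann-type methoxylation of both aryl bromides; the phenoxide formed in situ protects the aldehyde from methoxide, as in the technical syringaldehyde synthesis.

**Step 6**
Reactants: 11 syringaldehyde
Product: 12 3,5-dimethoxy-4-[(triisopropylsilyl)oxy]benzaldehyde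
Conditions: TIPSCl (1.2 equiv), imidazole (2.5 equiv), DMAP (cat.), DMF, 40 °C
Reagents that add atoms: chlorotriisopropylsilane, CC(C)[Si](Cl)(C(C)C)C(C)C
Why: Standard silylation of a phenol, which masks the OH that would otherwise open quinone-methide pathways in steps 7 and 8 and act as a peroxyl-radical scavenger in step 9.

**Step 7**
Reactants: 12 3,5-dimethoxy-4-[(triisopropylsilyl)oxy]benzaldehyde; 13 vinylmagnesium bromide
Product: 15 rac-1-{3,5-dimethoxy-4-[(triisopropylsilyl)oxy]phenyl}prop-2-en-1-yl benzoate, via bromomagnesium alkoxide 14 (not isolated)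
Conditions: 13 (1.3 equiv), THF, −20 → 0 °C; then BzCl (1.5 equiv), DMAP (10 mol %), 0 °C → rt; Et3N-buffered work-up
Reagents that add atoms: benzoyl chloride, O=C(Cl)c1ccccc1
Why: Grignard 1,2-addition to the aldehyde with in-situ O-acylation of the magnesium alkoxide; the benzoate is labile but any material that transposes to the linear cinnamyl benzoate is an equally good substrate for step 8, so the crude mixture is usable.

**Step 8**
Reactants: 6 1-(4-hydroxy-3-iodo-5-methoxyphenyl)ethan-1-one; 15 rac-1-{3,5-dimethoxy-4-[(triisopropylsilyl)oxy]phenyl}prop-2-en-1-yl benzoate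
Product: 17 1-{4-[((1S)-1-{3,5-dimethoxy-4-[(triisopropylsilyl)oxy]phenyl}prop-2-en-1-yl)oxy]-3-iodo-5-methoxyphenyl}ethan-1-one, via sodium 4-acetyl-2-iodo-6-methoxyphenolate 16 (not isolated)
Conditions: 6, NaH (1.0 equiv), THF, 0 °C; then 15 (1.15 equiv), [Ir(cod)Cl]2 (2 mol %), L (4 mol %, pre-activated with n-PrNH2), THF, rt
Reagents that add atoms: none
Why: Ir-catalysed asymmetric allylic etherification run as a kinetic asymmetric transformation of the racemic branched ester, in which both enantiomers of 15 ionise to interconverting allyl–iridium species and phenoxide 16 (ortho and para carbons all blocked, so only O-attack is possible) adds to the aryl-bearing terminus under ligand control to set C2 as S.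

**Step 9 (key step)**
Reactants: 17 1-{4-[((1S)-1-{3,5-dimethoxy-4-[(triisopropylsilyl)oxy]phenyl}prop-2-en-1-yl)oxy]-3-iodo-5-methoxyphenyl}ethan-1-one
Product: 20 1-[(2S,3R)-2-(4-hydroxy-3,5-dimethoxyphenyl)-3-(hydroxymethyl)-7-methoxy-2,3-dihydro-1-benzofuran-5-yl]ethan-1-one (target), via primary hydroperoxide 18 (not isolated), via silyl-protected alcohol 19 (not isolated)
Conditions: Bu3SnH (3 equiv, syringe pump), dry air, Et3B (10 mol %), PhMe, 0 °C; Ar purge; then HF·pyridine, pyridine, THF, 0 °C → rt
Reagents that add atoms: dioxygen (from air), O=O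
Why: Oxygenative aryl-radical cyclisation followed by fluoride desilylation, in which Bu3Sn• abstracts iodine, the aryl radical adds 5-exo-trig to the internal vinyl carbon through a chair-like Beckwith–Houk transition state with the C2 aryl group pseudo-equatorial (C3 set trans, 3R), the primary radical is captured by O2, hydroperoxide 18 is reduced by Bu3SnH to 19 and buffered HF removes the silyl group without opening the ring, the minor cis isomer being removed by chromatography of 20.

**Compound list**
1 | catechol (benzene-1,2-diol) | Oc1ccccc1O | starting material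
2 | 2-methoxyphenol (guaiacol) | COc1ccccc1O | intermediate
3 | acetic anhydride | CC(=O)OC(C)=O | starting material
4 | 2-methoxyphenyl acetate | COc1ccccc1OC(C)=O | intermediate (not isolated)
5 | 1-(4-hydroxy-3-methoxyphenyl)ethan-1-one (acetovanillone) | CC(=O)c1ccc(O)c(OC)c1 | intermediate
6 | 1-(4-hydroxy-3-iodo-5-methoxyphenyl)ethan-1-one | CC(=O)c1cc(I)c(O)c(OC)c1 | intermediate
7 | p-cresol (4-methylphenol) | Cc1ccc(O)cc1 | starting material
8 | 2,6-dibromo-4-methylphenol | Cc1cc(Br)c(O)c(Br)c1 | intermediate (not isolated)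
9 | 2,6-dibromo-4-(dibromomethyl)phenol | BrC(Br)c1cc(Br)c(O)c(Br)c1 | intermediate (not isolated)
10 | 3,5-dibromo-4-hydroxybenzaldehyde | O=Cc1cc(Br)c(O)c(Br)c1 | intermediate
11 | 4-hydroxy-3,5-dimethoxybenzaldehyde (syringaldehyde) | COc1cc(C=O)cc(OC)c1O | intermediate
12 | 3,5-dimethoxy-4-[(triisopropylsilyl)oxy]benzaldehyde | COc1cc(C=O)cc(OC)c1O[Si](C(C)C)(C(C)C)C(C)C | intermediate
13 | vinylmagnesium bromide | C=C[Mg]Br | starting material
14 | bromomagnesium 1-{3,5-dimethoxy-4-[(triisopropylsilyl)oxy]phenyl}prop-2-en-1-olate (racemic) | C=CC(O[Mg]Br)c1cc(OC)c(O[Si](C(C)C)(C(C)C)C(C)C)c(OC)c1 | intermediate (not isolated)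
15 | rac-1-{3,5-dimethoxy-4-[(triisopropylsilyl)oxy]phenyl}prop-2-en-1-yl benzoate | C=CC(OC(=O)c1ccccc1)c1cc(OC)c(O[Si](C(C)C)(C(C)C)C(C)C)c(OC)c1 | intermediate
16 | sodium 4-acetyl-2-iodo-6-methoxyphenolate | CC(=O)c1cc(I)c([O-])c(OC)c1.[Na+] | intermediate (not isolated)
17 | 1-{4-[((1S)-1-{3,5-dimethoxy-4-[(triisopropylsilyl)oxy]phenyl}prop-2-en-1-yl)oxy]-3-iodo-5-methoxyphenyl}ethan-1-one | CC(=O)c1cc(I)c(O[C@@H](C=C)c2cc(OC)c(O[Si](C(C)C)(C(C)C)C(C)C)c(OC)c2)c(OC)c1 | intermediate
18 | 1-[(2S,3R)-2-{3,5-dimethoxy-4-[(triisopropylsilyl)oxy]phenyl}-3-(hydroperoxymethyl)-7-methoxy-2,3-dihydro-1-benzofuran-5-yl]ethan-1-one | COc1cc([C@H]2Oc3c(OC)cc(C(C)=O)cc3[C@@H]2COO)cc(OC)c1O[Si](C(C)C)(C(C)C)C(C)C | intermediate (not isolated)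
19 | 1-[(2S,3R)-2-{3,5-dimethoxy-4-[(triisopropylsilyl)oxy]phenyl}-3-(hydroxymethyl)-7-methoxy-2,3-dihydro-1-benzofuran-5-yl]ethan-1-one | COc1cc([C@H]2Oc3c(OC)cc(C(C)=O)cc3[C@@H]2CO)cc(OC)c1O[Si](C(C)C)(C(C)C)C(C)C | intermediate (not isolated)
20 | 1-[(2S,3R)-2-(4-hydroxy-3,5-dimethoxyphenyl)-3-(hydroxymethyl)-7-methoxy-2,3-dihydro-1-benzofuran-5-yl]ethan-1-one | COc1cc([C@H]2Oc3c(OC)cc(C(C)=O)cc3[C@@H]2CO)cc(OC)c1O | target

**Totals**
Total step count: 9.
Longest linear sequence: 6 steps (7 → 10 → 11 → 12 → 15 → 17 → 20; the branch from 1 joins at step 8 after 3 steps).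

**Steps most likely to fail, with fallbacks**

Step 8. Phenoxide 16 is doubly ortho-substituted and weakly nucleophilic. Because 6 is an acidic phenol, ether 17 can re-ionise on iridium, which would erode ee and leak to the linear ether. The racemic branched ester also needs fast equilibration of the allyl–iridium diastereomers. Fallback, setting out from 12 and coming back at 17 (it also bypasses step 7): ethynylmagnesium bromide (THF, 0 °C) adds to 12 to give racemic 1-{3,5-dimethoxy-4-[(triisopropylsilyl)oxy]phenyl}prop-2-yn-1-ol F1. Acetylation (3, Et3N, DMAP, CH2Cl2) gives rac-1-{3,5-dimethoxy-4-[(triisopropylsilyl)oxy]phenyl}prop-2-yn-1-yl acetate F2. Copper-catalysed enantioselective propargylic etherification with 6 (CuOTf·1/2C6H6, the Ph-pybox enantiomer that leads to the S ether, iPr2NEt, ClCH2CH2Cl, 0 °C) proceeds through a copper allenylidene, which the electron-rich aryl group stabilises, and gives 1-{4-[((1S)-1-{3,5-dimethoxy-4-[(triisopropylsilyl)oxy]phenyl}prop-2-yn-1-yl)oxy]-3-iodo-5-methoxyphenyl}ethan-1-one F3. Semihydrogenation of the terminal alkyne (H2, Pd/CaCO3 poisoned with Pb(OAc)2, quinoline, EtOAc, rt, stopped at one equivalent) then gives 17.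

Step 9. Premature hydrogen transfer from Bu3SnH to the cyclised radical would give the 3-methyl compound. The early transition state of the aryl radical may give only modest trans:cis selectivity, and peroxyl chemistry may lower the yield. Fallback, setting out from 17 and coming back at 19: the chain oxygenation is replaced by persistent-radical capture with no dioxygen present. Bu3SnH (1.1 equiv) with TEMPO (4 equiv) in benzene at 70 °C generates the same aryl radical; after 5-exo cyclisation the primary radical couples with TEMPO faster than it can be reduced, giving 1-[(2S,3R)-2-{3,5-dimethoxy-4-[(triisopropylsilyl)oxy]phenyl}-7-methoxy-3-{[(2,2,6,6-tetramethylpiperidin-1-yl)oxy]methyl}-2,3-dihydro-1-benzofuran-5-yl]ethan-1-one F4. F4 is purified free of its cis isomer while still silylated, and its N–O bond is cleaved with Zn in AcOH/THF/H2O at 50 °C to give 19. 19 is then desilylated with HF·pyridine as in the second operation of step 9 to give 20.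

Step 2. The Fries shift can give the ortho-acyl isomer and the isomer acylated para to the methoxy group, which lowers the yield of 5 and complicates its purification. Fallback, setting out from 1 and coming back at 5: exhaustive methylation of 1 (MeI 2.5 equiv, K2CO3, acetone, reflux) gives symmetrical 1,2-dimethoxybenzene F5, for which Friedel–Crafts acetylation (3, AlCl3, CH2Cl2, 0 °C) can give only 1-(3,4-dimethoxyphenyl)ethan-1-one F6. Nucleophilic demethylation with NaSEt (DMF, 110 °C) removes selectively the methyl group para to the carbonyl, because that phenoxide is the better leaving group, and gives 5.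

**Further compounds**
F1 | step 8 | rac-1-{3,5-dimethoxy-4-[(triisopropylsilyl)oxy]phenyl}prop-2-yn-1-ol | C#CC(O)c1cc(OC)c(O[Si](C(C)C)(C(C)C)C(C)C)c(OC)c1
F2 | step 8 | rac-1-{3,5-dimethoxy-4-[(triisopropylsilyl)oxy]phenyl}prop-2-yn-1-yl acetate | C#CC(OC(C)=O)c1cc(OC)c(O[Si](C(C)C)(C(C)C)C(C)C)c(OC)c1
F3 | step 8 | 1-{4-[((1S)-1-{3,5-dimethoxy-4-[(triisopropylsilyl)oxy]phenyl}prop-2-yn-1-yl)oxy]-3-iodo-5-methoxyphenyl}ethan-1-one | CC(=O)c1cc(I)c(O[C@@H](C#C)c2cc(OC)c(O[Si](C(C)C)(C(C)C)C(C)C)c(OC)c2)c(OC)c1
F4 | step 9 | 1-[(2S,3R)-2-{3,5-dimethoxy-4-[(triisopropylsilyl)oxy]phenyl}-7-methoxy-3-{[(2,2,6,6-tetramethylpiperidin-1-yl)oxy]methyl}-2,3-dihydro-1-benzofuran-5-yl]ethan-1-one | COc1cc([C@H]2Oc3c(OC)cc(C(C)=O)cc3[C@@H]2CON4C(C)(C)CCCC4(C)C)cc(OC)c1O[Si](C(C)C)(C(C)C)C(C)C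
F5 | step 2 | 1,2-dimethoxybenzene | COc1ccccc1OC
F6 | step 2 | 1-(3,4-dimethoxyphenyl)ethan-1-one | COc1ccc(C(C)=O)cc1OC
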